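**Strategy.** The cyclohex-2-ene-1,4-dione ring is a 1,4-diketone whose two α-carbons are the adjacent quaternary carbons (the prenyl-bearing bridge carbon and the aryl-bearing bridgehead). It is therefore cut across that quaternary–quaternary bond and across the ring CH=CH into two three-carbon halves hanging on a preformed benzocycloheptene. In one acid-triggered operation a keto-acetal enol, unmasked by decarboxylation at the prenyl-bearing carbon, captures a tertiary propargylic cation at the benzylic ring carbon, closing the five-membered ring of the benzobicyclo[3.2.1]octadiene; the alkyne then undergoes metathesis with the acetal carbon, closing the enedione ring. The precursor is a 9-substituted 5-ethynyl-5-hydroxybenzocycloheptene carrying a tert-butyl β-keto ester with a dimethyl acetal.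

Key step: step 11

Assumption: the epi-quinidine-derived primary amine of step 5 is taken to give the (3S) adduct 10; if the facial sense proves opposite, the epi-quinine-derived pseudoenantiomer is used.

Step 1
Reactants: 1 2-bromo-1,4-dimethoxybenzene
Product: 2 2-bromo-3,6-dimethoxybenzaldehyde
Conditions: LiN(i-Pr)2, THF, −78 °C; DMF; aq. NH4Cl
Reagents that add atoms: N,N-dimethylformamide, CN(C)C=O
Why: Directed ortho-lithiation should remove the proton flanked by bromine and methoxy, and formylation of the aryllithium by DMF gives the aldehyde; no stereocentre is formed.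

Step 2
Reactants: 2 2-bromo-3,6-dimethoxybenzaldehyde; 3 allyltributylstannane
Product: 4 2-allyl-3,6-dimethoxybenzaldehyde
Conditions: Pd(PPh3)4 (5 mol %), toluene, 110 °C
Reagents that add atoms: none
Why: Stille cross-coupling of the aryl bromide, activated by the ortho formyl group, should install the allyl group that later supplies two carbons of the seven-membered ring.

Step 3
Reactants: 4 2-allyl-3,6-dimethoxybenzaldehyde; 5 1-(triphenyl-λ5-phosphanylidene)propan-2-one
Product: 6 (E)-4-(2-allyl-3,6-dimethoxyphenyl)but-3-en-2-one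
Conditions: toluene, 100 °C
Reagents that add atoms: none
Why: Wittig olefination with the stabilised ylide should give the (E)-enone, which serves as the Michael acceptor and brings the future ring methyl group.

Step 4
Reactants: 7 tert-butyl acetate; 8 methyl 2,2-dimethoxyacetate
Product: 9 tert-butyl 4,4-dimethoxy-3-oxobutanoate
Conditions: LiN(i-Pr)2 (2.1 equiv), THF, −78 to −20 °C; aq. NH4Cl
Reagents that add atoms: none
Why: Crossed Claisen condensation of the ester enolate with the acetal ester should give the β-keto ester that carries three carbons of the enedione ring, one of them masked as the acetal.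

Step 5
Reactants: 6 (E)-4-(2-allyl-3,6-dimethoxyphenyl)but-3-en-2-one; 9 tert-butyl 4,4-dimethoxy-3-oxobutanoate
Product: 10 tert-butyl (3S)-3-(2-allyl-3,6-dimethoxyphenyl)-2-(2,2-dimethoxyacetyl)-5-oxohexanoate
Conditions: 9-amino-9-deoxy-epi-quinidine (20 mol %), 2-hydroxybenzoic acid (40 mol %), toluene, 25 °C
Reagents that add atoms: none
Why: Organocatalytic asymmetric Michael addition through the chiral iminium ion of the enone should set the benzylic stereocentre by catalyst-controlled facial shielding, while the epimeric C-2 centre is of no consequence.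

Step 6
Reactants: 10 tert-butyl (3S)-3-(2-allyl-3,6-dimethoxyphenyl)-2-(2,2-dimethoxyacetyl)-5-oxohexanoate
Product: 11 tert-butyl (3S)-3-(2-allyl-3,6-dimethoxyphenyl)-2-(2,2-dimethoxyacetyl)-5-methylhex-5-enoate
Conditions: Ph3PCH3Br, KOt-Bu (excess), THF, 0 to 25 °C
Reagents that add atoms: methylenetriphenylphosphorane (made in the flask from methyltriphenylphosphonium bromide), C=P(c1ccccc1)(c1ccccc1)c1ccccc1
Why: Wittig methylenation should convert only the methyl ketone, because the β-keto ester is held as its enolate, which also suppresses retro-Michael cleavage.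

Step 7
Reactants: 11 tert-butyl (3S)-3-(2-allyl-3,6-dimethoxyphenyl)-2-(2,2-dimethoxyacetyl)-5-methylhex-5-enoate
Product: 12 tert-butyl 2-[(9S)-1,4-dimethoxy-7-methyl-8,9-dihydro-5H-benzo[7]annulen-9-yl]-4,4-dimethoxy-3-oxobutanoate
Conditions: second-generation Grubbs catalyst (5 mol %), CH2Cl2 (5 mM), 40 °C
Reagents that add atoms: none
Why: Ring-closing metathesis of the allyl and 2-methylallyl groups should close the benzocycloheptene and place the trisubstituted ring alkene exactly where the target has it.

Step 8
Reactants: 12 tert-butyl 2-[(9S)-1,4-dimethoxy-7-methyl-8,9-dihydro-5H-benzo[7]annulen-9-yl]-4,4-dimethoxy-3-oxobutanoate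
Product: 13 tert-butyl 2-(2,2-dimethoxyacetyl)-2-[(9R)-1,4-dimethoxy-7-methyl-8,9-dihydro-5H-benzo[7]annulen-9-yl]-5-methylhex-4-enoate
Conditions: NaH, prenyl bromide, DMF, 0 to 25 °C
Reagents that add atoms: prenyl bromide, CC(C)=CCBr
Why: C-alkylation of the β-keto ester enolate (acetoacetic ester alkylation) should install the prenyl group; the new quaternary centre forms as a mixture that is erased when the ester is lost in step 11.

Step 9
Reactants: 13 tert-butyl 2-(2,2-dimethoxyacetyl)-2-[(9R)-1,4-dimethoxy-7-methyl-8,9-dihydro-5H-benzo[7]annulen-9-yl]-5-methylhex-4-enoate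
Product: 14 tert-butyl 2-(2,2-dimethoxyacetyl)-2-[(9R)-1,4-dimethoxy-7-methyl-5-oxo-8,9-dihydro-5H-benzo[7]annulen-9-yl]-5-methylhex-4-enoate
Conditions: DDQ (2.5 equiv), CH2Cl2/H2O (10:1), 25 °C
Reagents that add atoms: water, O
Why: DDQ benzylic oxidation by hydride abstraction should occur at the CH2 that is both benzylic to the electron-rich arene and allylic, and further oxidation of the resulting alcohol gives the aryl enone.

Step 10
Reactants: 14 tert-butyl 2-(2,2-dimethoxyacetyl)-2-[(9R)-1,4-dimethoxy-7-methyl-5-oxo-8,9-dihydro-5H-benzo[7]annulen-9-yl]-5-methylhex-4-enoate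
Product: 15 tert-butyl 2-(2,2-dimethoxyacetyl)-2-[(9R)-5-ethynyl-5-hydroxy-1,4-dimethoxy-7-methyl-8,9-dihydro-5H-benzo[7]annulen-9-yl]-5-methylhex-4-enoate
Conditions: HC≡CMgBr, CeCl3, THF, −78 to 0 °C; aq. NH4Cl
Reagents that add atoms: ethynylmagnesium bromide, C#C[Mg]Br
Why: Grignard-type 1,2-addition of the alkynylcerium reagent should occur at the enone carbonyl, since the other ketone lies between a quaternary carbon and the acetal and the ester is tert-butyl; the carbinol centre forms as a mixture that is ionised in step 11.

Step 11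
Reactants: 15 tert-butyl 2-(2,2-dimethoxyacetyl)-2-[(9R)-5-ethynyl-5-hydroxy-1,4-dimethoxy-7-methyl-8,9-dihydro-5H-benzo[7]annulen-9-yl]-5-methylhex-4-enoate
Product: 17 bis(methyl ether) of the target, via bridged alkynyl keto acetal 16 (not isolated)
Conditions: BF3·OEt2 (5 equiv), CH2Cl2, −20 to 40 °C; aq. NaHCO3
Reagents that add atoms: none
Why: Proposed new method: BF3 cleaves the tert-butyl ester and ionises the tertiary propargylic (also allylic and benzylic) alcohol, the β-keto acid loses CO2 to give the enol at the prenyl-bearing carbon (its only enolisable position) and this enol is alkylated by the cation to give 16; the oxocarbenium ion of the dimethyl acetal is then attacked by the terminal alkyne carbon and the vinyl cation collapses through an oxetenium ion to the enone, so the ring CH=CH bond and the second ring ketone appear together. The closest known types are the acid-catalysed propargylic substitution of tertiary aryl propargylic alcohols by 1,3-dicarbonyl enols and the Lewis-acid-mediated intramolecular alkyne–carbonyl metathesis, whose coupling in one decarboxylative cascade has no precedent. The five-membered ring closes 5-exo-trig (enol-exo) onto the cation and the enedione ring closes 6-endo-dig. The benzylic CH centre set in step 5 is not touched and dictates the quaternary bridgehead, because the one-carbon bridge can only span the seven-membered ring on the face that carries the side chain; at the prenyl-bearing carbon allylic 1,3-strain in the tetrasubstituted enol should turn the acyl arm away from the ring CH2 and over the arene, which places prenyl over the three-carbon bridge as in the target. The step needs capture at the carbinol carbon and not at the allenyl or allylic termini, which only the five-membered closure allows, and attack of the alkyne on the acetal carbon in preference to the neighbouring ketone, which is shielded by the new quaternary carbon.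

Step 12
Reactants: 17 bis(methyl ether) of the target
Product: 19 target CNP0513322.1, via quinone 18 (not isolated)
Conditions: (NH4)2Ce(NO3)6 (2.5 equiv), MeCN/H2O, 0 °C; then Na2S2O4, H2O/EtOAc, 25 °C
Reagents that add atoms: water, O
Why: Oxidative demethylation of the 1,4-dimethoxyarene by tetravalent cerium should give the quinone without touching the electron-poor enedione or the trisubstituted alkenes, and dithionite reduction of the far more easily reduced quinone gives the hydroquinone; no stereocentre is affected.

**Compound list**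

1 | 2-bromo-1,4-dimethoxybenzene | COc1ccc(OC)c(Br)c1 | starting material
2 | 2-bromo-3,6-dimethoxybenzaldehyde | O=Cc1c(OC)ccc(OC)c1Br | intermediate
3 | allyltributylstannane | C=CC[Sn](CCCC)(CCCC)CCCC | starting material
4 | 2-allyl-3,6-dimethoxybenzaldehyde | O=Cc1c(OC)ccc(OC)c1CC=C | intermediate
5 | 1-(triphenyl-λ5-phosphanylidene)propan-2-one | CC(=O)C=P(c1ccccc1)(c1ccccc1)c1ccccc1 | starting material
6 | (E)-4-(2-allyl-3,6-dimethoxyphenyl)but-3-en-2-one | CC(=O)/C=C/c1c(OC)ccc(OC)c1CC=C | intermediate
7 | tert-butyl acetate | CC(=O)OC(C)(C)C | starting material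
8 | methyl 2,2-dimethoxyacetate | COC(OC)C(=O)OC | starting material
9 | tert-butyl 4,4-dimethoxy-3-oxobutanoate | COC(OC)C(=O)CC(=O)OC(C)(C)C | intermediate
10 | tert-butyl (3S)-3-(2-allyl-3,6-dimethoxyphenyl)-2-(2,2-dimethoxyacetyl)-5-oxohexanoate (both C-2 epimers) | CC(=O)C[C@H](c1c(OC)ccc(OC)c1CC=C)C(C(=O)OC(C)(C)C)C(=O)C(OC)OC | intermediate
11 | tert-butyl (3S)-3-(2-allyl-3,6-dimethoxyphenyl)-2-(2,2-dimethoxyacetyl)-5-methylhex-5-enoate (both C-2 epimers) | CC(=C)C[C@H](c1c(OC)ccc(OC)c1CC=C)C(C(=O)OC(C)(C)C)C(=O)C(OC)OC | intermediate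
12 | tert-butyl 2-[(9S)-1,4-dimethoxy-7-methyl-8,9-dihydro-5H-benzo[7]annulen-9-yl]-4,4-dimethoxy-3-oxobutanoate (both C-2 epimers) | CC1=CCc2c(OC)ccc(OC)c2[C@@H](C1)C(C(=O)OC(C)(C)C)C(=O)C(OC)OC | intermediate
13 | tert-butyl 2-(2,2-dimethoxyacetyl)-2-[(9R)-1,4-dimethoxy-7-methyl-8,9-dihydro-5H-benzo[7]annulen-9-yl]-5-methylhex-4-enoate (both C-2 epimers; same spatial arrangement at C-9 as in 12, the descriptor changes with substituent priority) | CC1=CCc2c(OC)ccc(OC)c2[C@@H](C1)C(CC=C(C)C)(C(=O)OC(C)(C)C)C(=O)C(OC)OC | intermediate
14 | tert-butyl 2-(2,2-dimethoxyacetyl)-2-[(9R)-1,4-dimethoxy-7-methyl-5-oxo-8,9-dihydro-5H-benzo[7]annulen-9-yl]-5-methylhex-4-enoate (both C-2 epimers) | CC1=CC(=O)c2c(OC)ccc(OC)c2[C@@H](C1)C(CC=C(C)C)(C(=O)OC(C)(C)C)C(=O)C(OC)OC | intermediate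
15 | tert-butyl 2-(2,2-dimethoxyacetyl)-2-[(9R)-5-ethynyl-5-hydroxy-1,4-dimethoxy-7-methyl-8,9-dihydro-5H-benzo[7]annulen-9-yl]-5-methylhex-4-enoate (epimers at C-2 and at the carbinol carbon) | CC1=CC(O)(C#C)c2c(OC)ccc(OC)c2[C@@H](C1)C(CC=C(C)C)(C(=O)OC(C)(C)C)C(=O)C(OC)OC | intermediate
16 | 1-[(5R,9R,10S)-5-ethynyl-1,4-dimethoxy-7-methyl-10-(3-methylbut-2-enyl)-8,9-dihydro-5H-5,9-methanobenzo[7]annulen-10-yl]-2,2-dimethoxyethanone (not isolated) | CC(C)=CC[C@@]1(C(=O)C(OC)OC)[C@@]2(C#C)C=C(C)C[C@@H]1c1c(OC)ccc(OC)c12 | intermediate
17 | bis(methyl ether) of the target: as 19 with both phenolic OH groups as OMe; S at the prenyl-bearing carbon, R at the aryl-bearing quaternary carbon, R at the benzylic CH | CC(C)=CC[C@@]12C(=O)C=CC(=O)[C@@]13C=C(C)C[C@@H]2c1c(OC)ccc(OC)c13 | intermediate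
18 | quinone of the target: as 19 with the hydroquinone ring as 1,4-benzoquinone (not isolated) | CC(C)=CC[C@@]12C(=O)C=CC(=O)[C@@]13C=C(C)C[C@@H]2C=1C(=O)C=CC(=O)C13 | intermediate
19 | CNP0513322.1: hydroquinone-fused 5,9-methanobenzo[7]annulene with the cyclohex-2-ene-1,4-dione ring fused across the bridge carbon and the quaternary bridgehead; S at the prenyl-bearing carbon, R at the aryl-bearing quaternary carbon, R at the benzylic CH | CC(C)=CC[C@@]12C(=O)C=CC(=O)[C@@]13C=C(C)C[C@@H]2c1c(O)ccc(O)c13 | target

**Step count and risks**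

Total step count: 12. Longest linear sequence: 11 steps (steps 1 to 3 and 5 to 12; step 4 is a side branch).

Steps most likely to fail:

Step 11 (Proposed new method). The cation may form before the enol is unmasked and be lost by a Meyer–Schuster-type hydroxyl shift or by elimination. The terminal alkyne may fail to engage the deactivated α-keto acetal. Rotamer control at the prenyl-bearing carbon may be poor. The fallback uses known chemistry in separate steps and sets out from 15. Treatment with Co2(CO)8 in CH2Cl2 should give the hexacarbonyldicobalt complex of 15, F1. BF3·OEt2 then removes the tert-butyl group, the acid loses CO2 and the enol is captured by the cobalt-stabilised cation in a Nicholas reaction to give the hexacarbonyldicobalt complex of the bridged alkyne, F2. Decomplexation with Fe(NO3)3·9H2O in ethanol should give 16. Hydration of the alkyne catalysed by Ph3PAuNTf2 in aqueous dioxane should give the bridged methyl ketone F3. TsOH in aqueous acetone at 55 °C should then hydrolyse the acetal and effect the intramolecular aldol condensation. The fallback comes back to the route at 17.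

Step 9. Hydride abstraction may also occur at the other benzylic C–H. Water may capture the allyl cation at its tertiary terminus and give a transposed tertiary alcohol. The fallback sets out from 12, before the prenyl group is present. A Schenck ene reaction with singlet oxygen (O2, tetraphenylporphyrin, visible light, CH2Cl2, −20 °C) followed by PPh3 should give the tertiary allylic alcohol tert-butyl 2-[(9S)-7-hydroxy-1,4-dimethoxy-7-methyl-8,9-dihydro-7H-benzo[7]annulen-9-yl]-4,4-dimethoxy-3-oxobutanoate F4. Babler–Dauben oxidation with [C5H5NH][CrO3Cl] should transpose it to the enone tert-butyl 2-[(9S)-1,4-dimethoxy-7-methyl-5-oxo-8,9-dihydro-5H-benzo[7]annulen-9-yl]-4,4-dimethoxy-3-oxobutanoate F5. Prenylation under the conditions of step 8 brings the fallback back to the route at 14.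

Step 5. Iminium formation may be slow with the doubly ortho-substituted aryl enone, and facial selectivity may be poor. The fallback reverses the roles of the partners and sets out from 4 and 9. Knoevenagel condensation (piperidine, acetic acid, benzene, reflux) should give tert-butyl 3-(2-allyl-3,6-dimethoxyphenyl)-2-(2,2-dimethoxyacetyl)prop-2-enoate F6. Enamine-catalysed asymmetric Michael addition of acetone (a chiral primary amine–thiourea catalyst, acetone as solvent) to this doubly activated alkene then forms the other bond at the benzylic carbon. The fallback comes back to the route at 10.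

Further compounds
F1 | step 11 | hexacarbonyldicobalt complex of the alkyne of 15 | CC1=CC(O)(C45[CH]6[Co]4(=C=O)(=C=O)(=C=O)[Co]56(=C=O)(=C=O)=C=O)c2c(OC)ccc(OC)c2[C@@H](C1)C(CC=C(C)C)(C(=O)OC(C)(C)C)C(=O)C(OC)OC
F2 | step 11 | hexacarbonyldicobalt complex of the alkyne of 16 | CC(C)=CC[C@@]1(C(=O)C(OC)OC)[C@@]2(C45[CH]6[Co]4(=C=O)(=C=O)(=C=O)[Co]56(=C=O)(=C=O)=C=O)C=C(C)C[C@@H]1c1c(OC)ccc(OC)c12
F3 | step 11 | 1-[(5R,9R,10S)-5-acetyl-1,4-dimethoxy-7-methyl-10-(3-methylbut-2-enyl)-8,9-dihydro-5H-5,9-methanobenzo[7]annulen-10-yl]-2,2-dimethoxyethanone | CC(C)=CC[C@@]1(C(=O)C(OC)OC)[C@@]2(C(C)=O)C=C(C)C[C@@H]1c1c(OC)ccc(OC)c12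
F4 | step 9 | tert-butyl 2-[(9S)-7-hydroxy-1,4-dimethoxy-7-methyl-8,9-dihydro-7H-benzo[7]annulen-9-yl]-4,4-dimethoxy-3-oxobutanoate (epimers at C-2 and C-7) | CC1(O)C=Cc2c(OC)ccc(OC)c2[C@@H](C1)C(C(=O)OC(C)(C)C)C(=O)C(OC)OC
F5 | step 9 | tert-butyl 2-[(9S)-1,4-dimethoxy-7-methyl-5-oxo-8,9-dihydro-5H-benzo[7]annulen-9-yl]-4,4-dimethoxy-3-oxobutanoate (both C-2 epimers) | CC1=CC(=O)c2c(OC)ccc(OC)c2[C@@H](C1)C(C(=O)OC(C)(C)C)C(=O)C(OC)OC
F6 | step 5 | tert-butyl 3-(2-allyl-3,6-dimethoxyphenyl)-2-(2,2-dimethoxyacetyl)prop-2-enoate (E/Z mixture) | C=CCc1c(OC)ccc(OC)c1C=C(C(=O)OC(C)(C)C)C(=O)C(OC)OC
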